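**Plan**
Rings: A trioxygenated benzene, B pyran (O5, C6), C dihydrofuran (O11), D methoxybenzene, E dimethylpyran; pterocarpan numbering.
Cuts, last-formed bond first: O5–C6 (ring B), C6a–C11a (ring C), C6a–aryl (ring D), the O11–C11a ether bond, the O–CMe2 bond of ring E, and the prenyl C–C bond on ring A.
Enabling feature: C11a–H is a benzylic ether C–H bond (alpha to O11, on the electron-rich ring A) lying 1,5 to C6a, the diazo-bearing carbon on ring D, so a rhodium carbenoid at C6a can insert into it.
Forward order: ring E on ring A (C-prenylation, silylation, acid cyclisation), ether link to ring D, diazo ester, ring C by C–H insertion, ring B by phenoxide alkylation.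
Stereochemistry: C6a and C11a are both set, cis, in the insertion by the chiral dirhodium carboxylate; no later step touches them.

Key step: step 7

Assumption: the sense of induction is taken from simple 2-(benzyloxy)aryl diazoacetates, where the S-configured phthaloyl-tert-leucinate catalyst is understood to give the (2R,3S) cis ester; Rh2(R-PTTL)4 (dirhodium tetrakis[N-phthaloyl-(R)-tert-leucinate], from (R)-tert-leucine, phthalic anhydride and Rh2(OAc)4) is therefore used, and its enantiomer would be used in the same way should the sense prove opposite.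

**Route**

Step 1
Reactants: 1 2,4,6-trihydroxybenzaldehyde; 2 1-bromo-3-methylbut-2-ene
Product: 3 2,4,6-trihydroxy-3-(3-methylbut-2-en-1-yl)benzaldehyde
Conditions: DBU (1.0 equiv), THF, 0 °C to rt, slow addition of 2 (1.0 equiv)
Reagents that add atoms: none
Why: Friedel–Crafts-type C-alkylation of the ambident phloroglucinol phenoxide by the soft allylic bromide, a known reaction of acylphloroglucinols; C3 and C5 of 1 are equivalent, so only one mono-C-prenyl product can form.

Step 2
Reactants: 3 2,4,6-trihydroxy-3-(3-methylbut-2-en-1-yl)benzaldehyde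
Product: 4 4,6-bis(tert-butyldimethylsilyloxy)-2-hydroxy-3-(3-methylbut-2-en-1-yl)benzaldehyde
Conditions: TBSCl (2.1 equiv), imidazole (4 equiv), DMF, 0 °C
Reagents that add atoms: tert-butyldimethylsilyl chloride, CC(C)(C)[Si](C)(C)Cl
Why: Imidazole-promoted silyl ether formation should take the para hydroxyl and the less hindered ortho hydroxyl, leaving free the hydroxyl flanked by the prenyl and formyl groups, which is the more crowded one and is then held in the hydrogen bond to the carbonyl.

Step 3
Reactants: 4 4,6-bis(tert-butyldimethylsilyloxy)-2-hydroxy-3-(3-methylbut-2-en-1-yl)benzaldehyde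
Product: 5 5,7-bis(tert-butyldimethylsilyloxy)-2,2-dimethylchroman-8-carbaldehyde
Conditions: Amberlyst 15 (dry, cat.), toluene, 60 °C
Reagents that add atoms: none
Why: Acid-catalysed Markovnikov cycloetherification of an ortho-prenylphenol, in which the tertiary cation is captured by the only free hydroxyl, so ring E can close only on the oxygen next to the formyl-bearing carbon; aryl silyl ethers should survive the resin in dry toluene.

Step 4
Reactants: 5 5,7-bis(tert-butyldimethylsilyloxy)-2,2-dimethylchroman-8-carbaldehyde
Product: 6 [5,7-bis(tert-butyldimethylsilyloxy)-2,2-dimethylchroman-8-yl]methanol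
Conditions: iBu2AlH (1.2 equiv), CH2Cl2, −78 °C; aq. potassium sodium tartrate
Reagents that add atoms: none
Why: Hydride 1,2-reduction of the aldehyde; the aluminium alkoxide formed at −78 °C is a poor nucleophile, which guards against migration of the neighbouring silyl group from the phenol oxygen to the benzylic oxygen.

Step 5
Reactants: 6 [5,7-bis(tert-butyldimethylsilyloxy)-2,2-dimethylchroman-8-yl]methanol; 7 2-iodo-5-methoxyphenol
Product: 8 8-[(2-iodo-5-methoxyphenoxy)methyl]-5,7-bis(tert-butyldimethylsilyloxy)-2,2-dimethylchroman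
Conditions: PPh3, DIAD, THF, 0 °C to rt
Reagents that add atoms: none
Why: Mitsunobu etherification, in which the acidic iodophenol is alkylated on oxygen by the phosphonium-activated primary benzylic alcohol under near-neutral conditions that the acid-labile trioxygenated benzyl alcohol and the silyl ethers tolerate.

Step 6
Reactants: 8 8-[(2-iodo-5-methoxyphenoxy)methyl]-5,7-bis(tert-butyldimethylsilyloxy)-2,2-dimethylchroman; 9 ethyl diazoacetate
Product: 10 ethyl 2-diazo-2-[2-({5,7-bis(tert-butyldimethylsilyloxy)-2,2-dimethylchroman-8-yl}methoxy)-4-methoxyphenyl]acetate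
Conditions: Pd(PPh3)4 (5 mol%), Ag2CO3 (0.5 equiv), Et3N (1.3 equiv), 9 (1.5 equiv), toluene, rt
Reagents that add atoms: none
Why: Palladium-catalysed cross-coupling of an aryl iodide with the C–H bond of ethyl diazoacetate (oxidative addition to zerovalent palladium, silver-assisted palladation of the diazo carbon, reductive elimination), which keeps the diazo group intact at room temperature.

Step 7
Reactants: 10 ethyl 2-diazo-2-[2-({5,7-bis(tert-butyldimethylsilyloxy)-2,2-dimethylchroman-8-yl}methoxy)-4-methoxyphenyl]acetate
Product: 11 ethyl (2S,3R)-2-[5,7-bis(tert-butyldimethylsilyloxy)-2,2-dimethylchroman-8-yl]-6-methoxy-2,3-dihydrobenzofuran-3-carboxylate (cis)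
Conditions: Rh2(R-PTTL)4 (2 mol%), toluene, −78 °C, slow addition of 10, then to −40 °C
Reagents that add atoms: none
Why: The dirhodium carboxylate expels N2 from 10 and the electrophilic donor/acceptor carbenoid at C6a takes the C11a–H bond through a three-centre, hydride-transfer-like transition state, forming C6a–C11a and releasing the catalyst. The closest known reaction type is the dirhodium-carboxylate-catalysed enantioselective intramolecular C–H insertion of 2-(benzyloxy)aryl diazoacetates into the benzylic ether C–H bond, which gives cis-2-aryl-2,3-dihydrobenzofuran-3-carboxylates. Ring C closes as a five-membered ring by 1,5-insertion along the path C6a–C(aryl)–C(aryl)–O11–C11a. Both stereocentres arise in this single event: the phthalimido tert-leucinate walls of the catalyst select one face of the carbenoid and one of the two enantiotopic C11a–H bonds, fixing C6a (3R in 11) and C11a (2S in 11), and the ring A aryl group points away from the catalyst surface in the transition state, which places it cis to the ester. The step needs selectivity for C11a–H over the OCH3, silyl methyl and chroman C–H bonds, over arene cyclopropanation and over carbene dimerisation; the 1,5 geometry, the hydridic character of a C–H bond alpha to O11 and benzylic to ring A, and slow addition at low temperature should secure it. The cold, neutral medium also keeps the kinetic cis ester from epimerising at C3.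

Step 8
Reactants: 11 ethyl (2S,3R)-2-[5,7-bis(tert-butyldimethylsilyloxy)-2,2-dimethylchroman-8-yl]-6-methoxy-2,3-dihydrobenzofuran-3-carboxylate
Product: 12 {(2S,3S)-2-[5,7-bis(tert-butyldimethylsilyloxy)-2,2-dimethylchroman-8-yl]-6-methoxy-2,3-dihydrobenzofuran-3-yl}methanol
Conditions: iBu2AlH (3 equiv), CH2Cl2, −78 °C to −40 °C; aq. potassium sodium tartrate
Reagents that add atoms: none
Why: Ester-to-primary-alcohol reduction with an electrophilic aluminium hydride, whose non-basic medium and low temperature avoid enolisation at C3, so the cis relationship is kept (the descriptor at C3 changes only through ligand priorities).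

Step 9
Reactants: 12 {(2S,3S)-2-[5,7-bis(tert-butyldimethylsilyloxy)-2,2-dimethylchroman-8-yl]-6-methoxy-2,3-dihydrobenzofuran-3-yl}methanol
Product: 13 {(2S,3S)-2-[5,7-bis(tert-butyldimethylsilyloxy)-2,2-dimethylchroman-8-yl]-6-methoxy-2,3-dihydrobenzofuran-3-yl}methyl methanesulfonate
Conditions: MsCl, Et3N, CH2Cl2, 0 °C
Reagents that add atoms: methanesulfonyl chloride, CS(=O)(=O)Cl
Why: Sulfonate ester formation (mesylation) of the primary alcohol turns the future C6 into an electrophile without touching either stereocentre.

Step 10
Reactants: 13 {(2S,3S)-2-[5,7-bis(tert-butyldimethylsilyloxy)-2,2-dimethylchroman-8-yl]-6-methoxy-2,3-dihydrobenzofuran-3-yl}methyl methanesulfonate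
Product: 15 CNP0207547.1 (6aS,11aS)-3-hydroxy-9-methoxypterocarpan bearing a 2,2-dimethyldihydropyran fused through O at C1 plus CH2 at C2, via diphenol mesylate 14 (not isolated)
Conditions: Bu4NF (3 equiv), THF, 0 °C to rt; aq. NH4Cl
Reagents that add atoms: none
Why: Fluoride-mediated desilylation followed by intramolecular Williamson etherification (6-exo-tet SN2), in which the phenoxide ortho to the C11a-bearing carbon displaces the primary mesylate and closes ring B while the para phenoxide cannot reach C6; substitution occurs at the CH2 carbon, so both stereocentres are carried over and the B/C fusion is cis.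

**Compound list**

1 | 2,4,6-trihydroxybenzaldehyde | O=Cc1c(O)cc(O)cc1O | starting material
2 | 1-bromo-3-methylbut-2-ene (prenyl bromide) | CC(C)=CCBr | starting material
3 | 2,4,6-trihydroxy-3-(3-methylbut-2-en-1-yl)benzaldehyde | O=Cc1c(O)cc(O)c(CC=C(C)C)c1O | intermediate
4 | 4,6-bis(tert-butyldimethylsilyloxy)-2-hydroxy-3-(3-methylbut-2-en-1-yl)benzaldehyde | O=Cc1c(O[Si](C)(C)C(C)(C)C)cc(O[Si](C)(C)C(C)(C)C)c(CC=C(C)C)c1O | intermediate
5 | 5,7-bis(tert-butyldimethylsilyloxy)-2,2-dimethylchroman-8-carbaldehyde | O=Cc1c(O[Si](C)(C)C(C)(C)C)cc(O[Si](C)(C)C(C)(C)C)c2CCC(C)(C)Oc12 | intermediate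
6 | [5,7-bis(tert-butyldimethylsilyloxy)-2,2-dimethylchroman-8-yl]methanol | OCc1c(O[Si](C)(C)C(C)(C)C)cc(O[Si](C)(C)C(C)(C)C)c2CCC(C)(C)Oc12 | intermediate
7 | 2-iodo-5-methoxyphenol | COc1ccc(I)c(O)c1 | starting material
8 | 8-[(2-iodo-5-methoxyphenoxy)methyl]-5,7-bis(tert-butyldimethylsilyloxy)-2,2-dimethylchroman | COc1ccc(I)c(OCc2c(O[Si](C)(C)C(C)(C)C)cc(O[Si](C)(C)C(C)(C)C)c3CCC(C)(C)Oc23)c1 | intermediate
9 | ethyl diazoacetate | CCOC(=O)C=[N+]=[N-] | starting material
10 | ethyl 2-diazo-2-[2-({5,7-bis(tert-butyldimethylsilyloxy)-2,2-dimethylchroman-8-yl}methoxy)-4-methoxyphenyl]acetate | CCOC(=O)C(=[N+]=[N-])c1ccc(OC)cc1OCc1c(O[Si](C)(C)C(C)(C)C)cc(O[Si](C)(C)C(C)(C)C)c2CCC(C)(C)Oc12 | intermediate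
11 | ethyl (2S,3R)-2-[5,7-bis(tert-butyldimethylsilyloxy)-2,2-dimethylchroman-8-yl]-6-methoxy-2,3-dihydrobenzofuran-3-carboxylate (cis) | COc1ccc2c(c1)O[C@H](c3c(O[Si](C)(C)C(C)(C)C)cc(O[Si](C)(C)C(C)(C)C)c4c3OC(C)(C)CC4)[C@@H]2C(=O)OCC | intermediate
12 | {(2S,3S)-2-[5,7-bis(tert-butyldimethylsilyloxy)-2,2-dimethylchroman-8-yl]-6-methoxy-2,3-dihydrobenzofuran-3-yl}methanol | COc1ccc2c(c1)O[C@H](c3c(O[Si](C)(C)C(C)(C)C)cc(O[Si](C)(C)C(C)(C)C)c4c3OC(C)(C)CC4)[C@@H]2CO | intermediate
13 | {(2S,3S)-2-[5,7-bis(tert-butyldimethylsilyloxy)-2,2-dimethylchroman-8-yl]-6-methoxy-2,3-dihydrobenzofuran-3-yl}methyl methanesulfonate | COc1ccc2c(c1)O[C@H](c3c(O[Si](C)(C)C(C)(C)C)cc(O[Si](C)(C)C(C)(C)C)c4c3OC(C)(C)CC4)[C@@H]2COS(C)(=O)=O | intermediate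
14 | [(2S,3S)-2-(5,7-dihydroxy-2,2-dimethylchroman-8-yl)-6-methoxy-2,3-dihydrobenzofuran-3-yl]methyl methanesulfonate (diphenol mesylate, present as phenoxide, not isolated) | COc1ccc2c(c1)O[C@H](c3c(O)cc(O)c4c3OC(C)(C)CC4)[C@@H]2COS(C)(=O)=O | intermediate
15 | CNP0207547.1, (6aS,11aS)-3-hydroxy-9-methoxypterocarpan with a 2,2-dimethyl-3,4-dihydro-2H-pyran ring fused at C1 (O) and C2 (CH2) | COc1ccc2c(c1)O[C@@H]1c3c(cc(O)c4c3OC(C)(C)CC4)OC[C@H]21 | target

**Count and risks**

Total steps: 10. Longest linear sequence: 10 steps (from 1 to 15).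

Step 7 (most likely to fail). With two ortho oxygen substituents on ring A, the benzylic C11a–H bond may fit the chiral pocket poorly. Insertion would then be slow, carbene dimerisation would compete, and enantiofacial or cis/trans discrimination could be lost. The fallback sets out from 10 and comes back at 11, and takes the stereochemistry from resolution instead of asymmetric catalysis. Compound 10 is decomposed with the compact achiral catalyst Rh2(OAc)4 (dirhodium tetraacetate) in CH2Cl2 at 0 °C, which should still give the kinetic cis insertion product, now as the racemic cis ester F1. The enantiomers are separated by preparative chromatography on a polysaccharide-based chiral stationary phase, and the (2S,3R) enantiomer is 11.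

Step 6. The bulky ortho benzyloxy substituent on the electron-rich iodide may slow the coupling, while the diazo compound is consumed by palladium or silver carbene formation. The fallback sets out from 8 and comes back at 10, and builds the diazo group by diazo transfer instead of coupling. Negishi-type coupling of 8 with the Reformatsky reagent BrZnCH2CO2Et (Pd2(dba)3, XPhos, THF, 60 °C) should give the ethyl arylacetate F2. Regitz diazo transfer with 4-acetamidobenzenesulfonyl azide and DBU in dry MeCN at 0 °C to rt, the usual way to 2-alkoxyaryl diazoacetates, then gives 10.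

Step 10. The free phenoxides ortho and para to C11a may expel O11 by quinone methide formation, which would scramble C11a before ring B closes. The mesylate may also be lost by elimination or by fluoride substitution. The fallback sets out from 12 and comes back at 15, and closes ring B by redox condensation instead of phenoxide displacement. Bu4NF buffered with AcOH in THF at 0 °C removes both silyl groups from 12 to give the triol F3. Intramolecular Mitsunobu etherification (PPh3, DIAD, THF, high dilution, 0 °C) then joins the ortho phenol oxygen to the primary carbon under near-neutral conditions and gives 15.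

**Further compounds**

F1 | step 7 | racemic ethyl cis-2-[5,7-bis(tert-butyldimethylsilyloxy)-2,2-dimethylchroman-8-yl]-6-methoxy-2,3-dihydrobenzofuran-3-carboxylate (1:1 mixture of 11 and its enantiomer) | COc1ccc2c(c1)O[C@H](c3c(O[Si](C)(C)C(C)(C)C)cc(O[Si](C)(C)C(C)(C)C)c4c3OC(C)(C)CC4)[C@@H]2C(=O)OCC.COc1ccc2c(c1)O[C@@H](c3c(O[Si](C)(C)C(C)(C)C)cc(O[Si](C)(C)C(C)(C)C)c4c3OC(C)(C)CC4)[C@H]2C(=O)OCC
F2 | step 6 | ethyl 2-[2-({5,7-bis(tert-butyldimethylsilyloxy)-2,2-dimethylchroman-8-yl}methoxy)-4-methoxyphenyl]acetate | CCOC(=O)Cc1ccc(OC)cc1OCc1c(O[Si](C)(C)C(C)(C)C)cc(O[Si](C)(C)C(C)(C)C)c2CCC(C)(C)Oc12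
F3 | step 10 | (2S,3S)-2-(5,7-dihydroxy-2,2-dimethylchroman-8-yl)-3-(hydroxymethyl)-6-methoxy-2,3-dihydrobenzofuran | COc1ccc2c(c1)O[C@H](c3c(O)cc(O)c4c3OC(C)(C)CC4)[C@@H]2CO
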